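**Retrosynthetic overview**
- The sulfate comes from the primary alcohol, and the alcohol from a benzyl(phenyl)carbamate. The CH2–CH bond next to the side-chain stereocentre is cut back to a vinyl-substituted bicyclic olefin and a racemic carbamate-protected bromohydrin (nickel-hydride enantioconvergent coupling, the proposed new step).
- The vinyl group comes from an allyl group by isomerizing ethenolysis. Ring A is closed last by cation–olefin cyclization of a monocyclic triene.
- The triene comes from an enol triflate and homoprenylzinc bromide (Negishi coupling). The enol triflate comes from a 2-allyl-2,3-dimethylcyclohexanone, made from 2-methylcyclohex-2-en-1-one by copper-catalysed asymmetric conjugate methylation and enolate allylation (both ring stereocentres).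
- The bromohydrin carbamate comes from methyl pent-4-enoate and 3-bromofuran (B-alkyl Suzuki coupling), then α-bromination, reduction and carbamoylation.
- Ring order: ring B is present in the starting enone, the furan arrives intact, ring A is formed in step 4.

Assumption: the target is taken as drawn, the free hydrogen sulfate, which is liberated in the last operation and should be kept cold and dilute (the sodium salt is the storage form).

**Step 1**
Reactants: 1 2-methylcyclohex-2-en-1-one; 2 3-iodoprop-1-ene (allyl iodide)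
Product: 4 (2R,3S)-2,3-dimethyl-2-(prop-2-en-1-yl)cyclohexan-1-one, via magnesium enolate 3 (not isolated)
Conditions: MeMgBr, Cu(OTf)2 (3 mol %), chiral hydroxyalkyl imidazolinium salt (NHC precursor, 4 mol %, antipode giving 3S), Et2O, −30 °C; then 2, DMPU, THF, −30 °C → rt
Reagents that add atoms: methylmagnesium bromide, C[Mg]Br
Why: Copper-catalysed asymmetric conjugate addition sets C3 as S under ligand control, and the regiodefined enolate is then allylated (SN2) anti to the neighbouring C3 methyl group, which gives the 2R quaternary centre with the two methyl groups cis (tandem conjugate addition–enolate alkylation).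

**Step 2**
Reactants: 4 (2R,3S)-2,3-dimethyl-2-(prop-2-en-1-yl)cyclohexan-1-one
Product: 6 (5S,6R)-5,6-dimethyl-6-(prop-2-en-1-yl)cyclohex-1-en-1-yl trifluoromethanesulfonate, via potassium enolate 5 (not isolated)
Conditions: KN(SiMe3)2, THF, −78 °C; then PhNTf2, −78 → 0 °C
Reagents that add atoms: N-phenylbis(trifluoromethanesulfonimide), O=S(=O)(N(c1ccccc1)S(=O)(=O)C(F)(F)F)C(F)(F)F
Why: Only C6 carries α-hydrogens, so enolization and O-sulfonylation (enol triflate formation) give a single regioisomer and leave both stereocentres untouched.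

**Step 3**
Reactants: 6 (5S,6R)-5,6-dimethyl-6-(prop-2-en-1-yl)cyclohex-1-en-1-yl trifluoromethanesulfonate; 7 5-bromo-2-methylpent-2-ene
Product: 9 (5S,6R)-5,6-dimethyl-1-(4-methylpent-3-en-1-yl)-6-(prop-2-en-1-yl)cyclohex-1-ene, via homoprenylzinc bromide 8 (not isolated)
Conditions: 7, Zn, LiCl, THF, 45 °C; then 6, Pd(dppf)Cl2 (5 mol %), THF/NMP, 60 °C
Reagents that add atoms: none
Why: Negishi cross-coupling of an alkenyl triflate with a primary alkylzinc halide, in which the wide-bite-angle dppf ligand favours reductive elimination over β-hydride elimination.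

**Step 4**
Reactants: 9 (5S,6R)-5,6-dimethyl-1-(4-methylpent-3-en-1-yl)-6-(prop-2-en-1-yl)cyclohex-1-ene
Product: 10 (1R,2S)-1,2,5,5-tetramethyl-1-(prop-2-en-1-yl)-1,2,3,4,5,6,7,8-octahydronaphthalene
Conditions: MeSO3H (1.5 equiv), CH2Cl2, −20 → 0 °C
Reagents that add atoms: none
Why: Protonation of the trisubstituted side-chain olefin gives a tertiary cation that is captured 6-endo by the ring olefin (cation–olefin cyclization), and loss of the C4a proton gives the tetrasubstituted ring-fusion olefin, while the far less basic monosubstituted allyl olefin stays out of the reaction.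

**Step 5**
Reactants: 10 (1R,2S)-1,2,5,5-tetramethyl-1-(prop-2-en-1-yl)-1,2,3,4,5,6,7,8-octahydronaphthalene
Product: 12 (1R,2S)-1-ethenyl-1,2,5,5-tetramethyl-1,2,3,4,5,6,7,8-octahydronaphthalene, via propenyl isomer 11 (not isolated)
Conditions: [Pd(μ-Br)(P(t-Bu)3)]2 (1 mol %), second-generation Hoveyda–Grubbs catalyst RuCl2(H2IMes)(=CH-C6H4-2-O-i-Pr) (5 mol %), ethylene (10 bar), toluene, 50 °C
Reagents that add atoms: ethylene, C=C
Why: Isomerizing ethenolysis, in which a palladium hydride moves the allyl double bond one position (the quaternary carbon stops further migration) and ruthenium-catalysed cross metathesis with ethylene trims the propenyl group to vinyl; the hindered tetrasubstituted olefin is inert to both catalysts.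

**Step 6**
Reactants: 13 methyl pent-4-enoate; 14 3-bromofuran
Product: 16 methyl 5-(furan-3-yl)pentanoate, via alkylborane 15 (not isolated)
Conditions: 9-BBN, THF, 0 °C → rt; then 14, Pd(dppf)Cl2 (3 mol %), K3PO4 (aq), DMF, 50 °C
Reagents that add atoms: none
Why: Anti-Markovnikov hydroboration of the terminal olefin followed by B-alkyl Suzuki–Miyaura coupling with the heteroaryl bromide; the ester tolerates both operations.

**Step 7**
Reactants: 16 methyl 5-(furan-3-yl)pentanoate
Product: 18 rac-methyl 2-bromo-5-(furan-3-yl)pentanoate, via lithium enolate 17 (not isolated)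
Conditions: LiN(i-Pr)2, THF, −78 °C; then BrCCl2CCl2Br, −78 °C
Reagents that add atoms: 1,2-dibromo-1,1,2,2-tetrachloroethane, BrC(Cl)(Cl)C(Cl)(Cl)Br
Why: Electrophilic bromination of the ester enolate with a positive-bromine donor that does not attack the furan at −78 °C; a racemic bromide is all that the later enantioconvergent coupling needs.

**Step 8**
Reactants: 18 rac-methyl 2-bromo-5-(furan-3-yl)pentanoate
Product: 19 rac-2-bromo-5-(furan-3-yl)pentan-1-ol
Conditions: i-Bu2AlH (2.3 equiv), CH2Cl2, −78 → −20 °C; Rochelle salt work-up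
Reagents that add atoms: none
Why: Hydride reduction of the ester to the primary alcohol at low temperature leaves the secondary C–Br bond intact, and the non-basic aluminium alkoxide does not close to the epoxide.

**Step 9**
Reactants: 19 rac-2-bromo-5-(furan-3-yl)pentan-1-ol
Product: 20 rac-2-bromo-5-(furan-3-yl)pentyl benzyl(phenyl)carbamate
Conditions: PhN(Bn)C(O)Cl, pyridine, DMAP (10 mol %), CH2Cl2, 40 °C
Reagents that add atoms: N-benzyl-N-phenylcarbamoyl chloride, O=C(Cl)N(Cc1ccccc1)c1ccccc1
Why: DMAP-catalysed O-carbamoylation under weakly basic conditions installs the nickel-directing carbamate without epoxide formation from the bromohydrin.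

**Step 10**
Reactants: 12 (1R,2S)-1-ethenyl-1,2,5,5-tetramethyl-1,2,3,4,5,6,7,8-octahydronaphthalene; 20 rac-2-bromo-5-(furan-3-yl)pentyl benzyl(phenyl)carbamate (1.5 equiv)
Product: 21 (2R)-5-(furan-3-yl)-2-{2-[(1R,2S)-1,2,5,5-tetramethyl-1,2,3,4,5,6,7,8-octahydronaphthalen-1-yl]ethyl}pentyl benzyl(phenyl)carbamate
Conditions: NiBr2·glyme (10 mol %), chiral bis(oxazoline) ligand (12 mol %, antipode giving 2R), (EtO)3SiH (2 equiv), K3PO4·H2O (2.5 equiv), i-Pr2O/DMA, 0 °C → rt
Reagents that add atoms: none
Why: Proposed new method: a nickel-hydride enantioconvergent hydroalkylation in which the olefin of 12, not a preformed alkylmetal, is the nucleophile towards the racemic carbamate-bearing secondary bromide 20 — L*Ni–H (from NiBr2, silane and phosphate) adds anti-Markovnikov to the vinyl group (the quaternary neighbour rules out branched insertion and chain walking), the primary alkylnickel abstracts bromine from 20 to give a secondary radical that recombines with nickel while the carbamate C=O is chelated, and C(sp3)–C(sp3) reductive elimination from the chiral dialkylnickel sets C2 as R from both enantiomers of 20 under ligand control; the closest known reactions are the nickel/chiral diamine stereoconvergent alkyl–alkyl Suzuki coupling of acylated bromohydrins with alkyl-9-BBN reagents and the nickel-hydride coupling of terminal olefins with racemic α-halo amides.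

**Step 11**
Reactants: 21 (2R)-5-(furan-3-yl)-2-{2-[(1R,2S)-1,2,5,5-tetramethyl-1,2,3,4,5,6,7,8-octahydronaphthalen-1-yl]ethyl}pentyl benzyl(phenyl)carbamate
Product: 22 (2R)-5-(furan-3-yl)-2-{2-[(1R,2S)-1,2,5,5-tetramethyl-1,2,3,4,5,6,7,8-octahydronaphthalen-1-yl]ethyl}pentan-1-ol
Conditions: LiAlH4, THF, 0 → 50 °C
Reagents that add atoms: none
Why: Hydride reduction cleaves the carbamate to the primary alcohol and N-benzyl-N-methylaniline without touching the stereocentre, the furan or the tetrasubstituted olefin.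

**Step 12**
Reactants: 22 (2R)-5-(furan-3-yl)-2-{2-[(1R,2S)-1,2,5,5-tetramethyl-1,2,3,4,5,6,7,8-octahydronaphthalen-1-yl]ethyl}pentan-1-ol
Product: 24 (2R)-5-(furan-3-yl)-2-{2-[(1R,2S)-1,2,5,5-tetramethyl-1,2,3,4,5,6,7,8-octahydronaphthalen-1-yl]ethyl}pentyl hydrogen sulfate, via pyridinium sulfate 23 (not isolated)
Conditions: SO3·pyridine (3 equiv), pyridine, 0 °C → rt; then Dowex 50W (H+ form), MeOH/H2O, 0 °C
Reagents that add atoms: sulfur trioxide–pyridine complex, [O-]S(=O)(=O)[n+]1ccccc1
Why: O-sulfation of the primary alcohol with the pyridine-moderated SO3 donor is much faster than furan sulfonation at room temperature, and cold cation exchange gives the acid form.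

**Compound list**
1 | 2-methylcyclohex-2-en-1-one | CC1=CCCCC1=O | starting material
2 | 3-iodoprop-1-ene (allyl iodide) | C=CCI | starting material
3 | bromomagnesium (3S)-2,3-dimethylcyclohex-1-en-1-olate | C[C@H]1CCCC(O[Mg]Br)=C1C | intermediate
4 | (2R,3S)-2,3-dimethyl-2-(prop-2-en-1-yl)cyclohexan-1-one | C[C@H]1CCCC(=O)[C@]1(C)CC=C | intermediate
5 | potassium (5S,6R)-5,6-dimethyl-6-(prop-2-en-1-yl)cyclohex-1-en-1-olate | C[C@H]1CCC=C([O-])[C@]1(C)CC=C.[K+] | intermediate
6 | (5S,6R)-5,6-dimethyl-6-(prop-2-en-1-yl)cyclohex-1-en-1-yl trifluoromethanesulfonate | C[C@H]1CCC=C(OS(=O)(=O)C(F)(F)F)[C@]1(C)CC=C | intermediate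
7 | 5-bromo-2-methylpent-2-ene | CC(C)=CCCBr | starting material
8 | (4-methylpent-3-en-1-yl)zinc bromide | CC(C)=CCC[Zn]Br | intermediate
9 | (5S,6R)-5,6-dimethyl-1-(4-methylpent-3-en-1-yl)-6-(prop-2-en-1-yl)cyclohex-1-ene | C[C@H]1CCC=C(CCC=C(C)C)[C@]1(C)CC=C | intermediate
10 | (1R,2S)-1,2,5,5-tetramethyl-1-(prop-2-en-1-yl)-1,2,3,4,5,6,7,8-octahydronaphthalene | C[C@H]1CCC2=C(CCCC2(C)C)[C@]1(C)CC=C | intermediate
11 | (1S,2S)-1,2,5,5-tetramethyl-1-[(1E)-prop-1-en-1-yl]-1,2,3,4,5,6,7,8-octahydronaphthalene (same spatial arrangement as 10; the descriptor changes by priority only) | C[C@H]1CCC2=C(CCCC2(C)C)[C@]1(C)/C=C/C | intermediate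
12 | (1R,2S)-1-ethenyl-1,2,5,5-tetramethyl-1,2,3,4,5,6,7,8-octahydronaphthalene | C[C@H]1CCC2=C(CCCC2(C)C)[C@]1(C)C=C | intermediate
13 | methyl pent-4-enoate | C=CCCC(=O)OC | starting material
14 | 3-bromofuran | Brc1ccoc1 | starting material
15 | methyl 5-(9-borabicyclo[3.3.1]nonan-9-yl)pentanoate | COC(=O)CCCCB1C2CCCC1CCC2 | intermediate
16 | methyl 5-(furan-3-yl)pentanoate | COC(=O)CCCCc1ccoc1 | intermediate
17 | lithium 5-(furan-3-yl)-1-methoxypent-1-en-1-olate | COC([O-])=CCCCc1ccoc1.[Li+] | intermediate
18 | rac-methyl 2-bromo-5-(furan-3-yl)pentanoate | COC(=O)C(Br)CCCc1ccoc1 | intermediate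
19 | rac-2-bromo-5-(furan-3-yl)pentan-1-ol | OCC(Br)CCCc1ccoc1 | intermediate
20 | rac-2-bromo-5-(furan-3-yl)pentyl benzyl(phenyl)carbamate | O=C(OCC(Br)CCCc1ccoc1)N(Cc1ccccc1)c1ccccc1 | intermediate
21 | (2R)-5-(furan-3-yl)-2-{2-[(1R,2S)-1,2,5,5-tetramethyl-1,2,3,4,5,6,7,8-octahydronaphthalen-1-yl]ethyl}pentyl benzyl(phenyl)carbamate | C[C@H]1CCC2=C(CCCC2(C)C)[C@]1(C)CC[C@@H](CCCc1ccoc1)COC(=O)N(Cc1ccccc1)c1ccccc1 | intermediate
22 | (2R)-5-(furan-3-yl)-2-{2-[(1R,2S)-1,2,5,5-tetramethyl-1,2,3,4,5,6,7,8-octahydronaphthalen-1-yl]ethyl}pentan-1-ol | C[C@H]1CCC2=C(CCCC2(C)C)[C@]1(C)CC[C@@H](CCCc1ccoc1)CO | intermediate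
23 | pyridinium (2R)-5-(furan-3-yl)-2-{2-[(1R,2S)-1,2,5,5-tetramethyl-1,2,3,4,5,6,7,8-octahydronaphthalen-1-yl]ethyl}pentyl sulfate | C[C@H]1CCC2=C(CCCC2(C)C)[C@]1(C)CC[C@@H](CCCc1ccoc1)COS(=O)(=O)[O-].c1cc[nH+]cc1 | intermediate
24 | (2R)-5-(furan-3-yl)-2-{2-[(1R,2S)-1,2,5,5-tetramethyl-1,2,3,4,5,6,7,8-octahydronaphthalen-1-yl]ethyl}pentyl hydrogen sulfate | C[C@H]1CCC2=C(CCCC2(C)C)[C@]1(C)CC[C@@H](CCCc1ccoc1)COS(=O)(=O)O | target

**Step count**
Total: 12 steps. Longest linear sequence: 8 steps (steps 1–5, then 10–12); the side-chain branch (steps 6–9) joins at step 10.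

**Three steps most likely to fail**

Step 10 (the proposed new coupling). The risks are slow nickel-hydride insertion into the neopentyl-type olefin, simple reduction of the bromide, or poor enantiocontrol. The fallback is known chemistry and replaces the olefin/silane manifold by a preformed alkylborane. Setting out from 12, hydroboration with 9-BBN (THF, rt) gives 9-{2-[(1R,2S)-1,2,5,5-tetramethyl-1,2,3,4,5,6,7,8-octahydronaphthalen-1-yl]ethyl}-9-borabicyclo[3.3.1]nonane F7. F7 is coupled with 20 in the stereoconvergent nickel/chiral diamine alkyl–alkyl Suzuki reaction of acylated bromohydrins (NiBr2·diglyme, N,N′-dimethyl-1,2-diphenylethane-1,2-diamine of the appropriate configuration, KOt-Bu, i-BuOH, i-Pr2O, rt). The route is rejoined at 21.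

Step 4 (cation–olefin cyclization). The risks are formation of the 1(8a)-olefin isomer, a methyl shift from the neighbouring quaternary carbon, or attack on the allyl group. The fallback closes ring A by acylation and installs the gem-dimethyl group afterwards. Setting out from 6, Negishi coupling (Pd(dppf)Cl2, THF/NMP) with (4-methoxy-4-oxobutyl)zinc bromide F2, made from methyl 4-bromobutanoate F1 with Zn/LiCl, gives methyl 4-[(5S,6R)-5,6-dimethyl-6-(prop-2-en-1-yl)cyclohex-1-en-1-yl]butanoate F3. LiOH (THF/H2O) gives 4-[(5S,6R)-5,6-dimethyl-6-(prop-2-en-1-yl)cyclohex-1-en-1-yl]butanoic acid F4. (CF3CO)2O in CH2Cl2 at 0 °C effects intramolecular acylation of the ring olefin to (5R,6S)-5,6-dimethyl-5-(prop-2-en-1-yl)-3,4,5,6,7,8-hexahydronaphthalen-1(2H)-one F5; loss of the proton α to the new carbonyl fixes the double bond at the ring fusion. Geminal dimethylation of the carbonyl with Me2TiCl2 (CH2Cl2, −30 → 0 °C) rejoins the route at 10.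

Step 5 (isomerizing ethenolysis). The risk is that metathesis at the propenyl group next to the quaternary carbon is too slow. The fallback replaces metathesis by oxidative cleavage and olefination. Setting out from 10, RuHCl(CO)(PPh3)3 (toluene, 80 °C) gives 11, which is isolated. OsO4 (cat.)/NaIO4 with 2,6-lutidine in dioxane/H2O cleaves only the unhindered propenyl olefin to (1R,2S)-1,2,5,5-tetramethyl-1,2,3,4,5,6,7,8-octahydronaphthalene-1-carbaldehyde F6. Wittig methylenation with Ph3P=CH2 (THF, 0 °C → rt) rejoins the route at 12.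

**Further compounds**
F1 | step 4 | methyl 4-bromobutanoate | COC(=O)CCCBr
F2 | step 4 | (4-methoxy-4-oxobutyl)zinc bromide | COC(=O)CCC[Zn]Br
F3 | step 4 | methyl 4-[(5S,6R)-5,6-dimethyl-6-(prop-2-en-1-yl)cyclohex-1-en-1-yl]butanoate | C[C@H]1CCC=C(CCCC(=O)OC)[C@]1(C)CC=C
F4 | step 4 | 4-[(5S,6R)-5,6-dimethyl-6-(prop-2-en-1-yl)cyclohex-1-en-1-yl]butanoic acid | C[C@H]1CCC=C(CCCC(=O)O)[C@]1(C)CC=C
F5 | step 4 | (5R,6S)-5,6-dimethyl-5-(prop-2-en-1-yl)-3,4,5,6,7,8-hexahydronaphthalen-1(2H)-one | C[C@H]1CCC2=C(CCCC2=O)[C@]1(C)CC=C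
F6 | step 5 | (1R,2S)-1,2,5,5-tetramethyl-1,2,3,4,5,6,7,8-octahydronaphthalene-1-carbaldehyde | C[C@H]1CCC2=C(CCCC2(C)C)[C@]1(C)C=O
F7 | step 10 | 9-{2-[(1R,2S)-1,2,5,5-tetramethyl-1,2,3,4,5,6,7,8-octahydronaphthalen-1-yl]ethyl}-9-borabicyclo[3.3.1]nonane | C[C@H]1CCC2=C(CCCC2(C)C)[C@]1(C)CCB1C2CCCC1CCC2
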